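**Plan**

1. Germacrane numbering is used throughout (oxirane C1/C10, acetoxy carbons C3 and C9, alkene C4=C5, lactone C6–O/C12, ring fusion C7, CHMe C11). The retrosynthesis cuts the two acetates, then C1–C10, then C3–C4, then C4=C5, and last the C5=C10 bond of a cyclohexene template that goes back to (R)-carvone (C5–C14).
2. Enabling feature: C1–C10 is both a bond of the ten-membered carbocycle and the C–C bond of the oxirane. C10 carries O and CH3 (a latent methyl ketone beside the C9 oxygen stereocentre) and C1 is a CH beside a CH2 (a latent sulfonium ylide), so one ylide addition closes both rings.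
3. Forward: carvone → conjugated diene acid → palladium-catalysed cis-1,4-acetoxylactonisation (lactone ring, C6–O, C9–O) → ozonolysis opens the template to the C5 aldehyde and C10 ketone → (Z)-iodo-olefination and Ni/Cr coupling add C4, C15 and C1–C3 → C1 diphenylsulfonium salt → ylide macrocyclisation to the epoxycyclodecene → desilylation, acetylation.
4. Stereochemistry: C7 from (R)-carvone; C6 and C9 from the palladium step (both cis to the C7 side chain); C11 by kinetic protonation; 4Z from the iodo-ylide; C3 from a chiral chromium ligand; C10 by Felkin–Anh control from C9; C1 by the ring (cis-oxirane).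
5. Helpers: the six-membered template ring (cleaved in step 9), Ph2S+ at C1 (expelled in step 15) and the silyl ethers at O3/O9 (removed in step 16).

Key step: step 15

Remark: (R)-carvone 1, ethyltriphenylphosphonium iodide 15 and 3-[(tert-butyldimethylsilyl)oxy]propanal 17 are taken as purchased; TBS = tert-butyldimethylsilyl.

**Step 1**
Reactants: 1 (R)-(−)-carvone
Product: 3 (3R)-6-methyl-3-(prop-1-en-2-yl)cyclohexa-1,5-dien-1-yl trifluoromethanesulfonate, via lithium dienolate 2 (not isolated)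
Conditions: LiN(iPr)2, THF, −78 °C; PhNTf2, −78 → 0 °C
Reagents that add atoms: N-phenylbis(trifluoromethanesulfonimide), O=S(=O)(N(c1ccccc1)S(=O)(=O)C(F)(F)F)C(F)(F)F; lithium diisopropylamide, CC(C)[N-]C(C)C.[Li+] (lithium in 2 only)
Why: Kinetic deprotonation of the enone at the α′-CH2 (the future C6) gives the cross-conjugated dienolate, which is O-triflated (enol triflate formation); the C7 stereocentre is not touched.

**Step 2**
Reactants: 3 dienyl triflate
Product: 4 (5R)-2-methyl-5-(prop-1-en-2-yl)cyclohexa-1,3-diene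
Conditions: Pd(OAc)2 (3 mol %), PPh3, HCO2H, Et3N, DMF, 50 °C
Reagents that add atoms: none
Why: Palladium-catalysed formate reduction of an enol triflate replaces C–OTf by C–H and leaves the conjugated diene (C6=C5–C10=C9) in place.

**Step 3**
Reactants: 4 triene
Product: 6 2-[(1R)-4-methylcyclohexa-2,4-dien-1-yl]propan-1-ol (both C2 epimers), via B-alkyl-9-BBN adduct 5 (not isolated)
Conditions: 9-BBN, THF, 0 → 23 °C; then NaOH, H2O2, 0 °C
Reagents that add atoms: hydrogen peroxide, OO; 9-borabicyclo[3.3.1]nonane, B1C2CCCC1CCC2 (boron bicycle in 5 only)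
Why: Hydroboration–oxidation with the bulky borane should select the 1,1-disubstituted isopropenyl alkene over the ring diene and give the primary alcohol; C11 forms without control and is corrected in step 8.

**Step 4**
Reactants: 6 dienyl propanol
Product: 7 2-[(1R)-4-methylcyclohexa-2,4-dien-1-yl]propanoic acid (both C2 epimers)
Conditions: TEMPO (20 mol %), PhI(OAc)2 (2.2 equiv), MeCN–H2O, 0 → 23 °C
Reagents that add atoms: water, O
Why: Oxoammonium-mediated oxidation takes the primary alcohol to the carboxylic acid under near-neutral conditions that should spare the diene.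

**Step 5**
Reactants: 7 diene acid
Product: 8 (3aS,5S,7aR)-3,6-dimethyl-2-oxo-2,3,3a,4,5,7a-hexahydro-1-benzofuran-5-yl acetate (both C3 epimers)
Conditions: Pd(OAc)2 (5 mol %), p-benzoquinone (2 equiv), LiCl (20 mol %), LiOAc, AcOH–acetone, 23 °C
Reagents that add atoms: acetic acid, CC(=O)O
Why: In this palladium-catalysed intramolecular 1,4-oxidation of a conjugated diene, the carboxylate adds to diene terminus C6 anti to palladium (cis-fused γ-lactone) and, with chloride on the metal, acetate attacks the π-allyl terminus C9 externally, so C6–O, C9–O and the C7–C11 bond should come out all cis.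

**Step 6**
Reactants: 8 acetoxy lactone
Product: 9 (3aS,5S,7aR)-5-hydroxy-3,6-dimethyl-3a,4,5,7a-tetrahydro-1-benzofuran-2(3H)-one (both C3 epimers)
Conditions: K2CO3 (0.2 equiv), MeOH, 0 °C
Reagents that add atoms: none
Why: Transesterification removes the allylic acetate; any opened hydroxy ester should reclose to the γ-lactone on neutralisation.

**Step 7**
Reactants: 9 hydroxy lactone
Product: 10 (3aS,5S,7aR)-5-[(tert-butyldimethylsilyl)oxy]-3,6-dimethyl-3a,4,5,7a-tetrahydro-1-benzofuran-2(3H)-one (both C3 epimers)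
Conditions: TBSCl, imidazole, DMF, 23 °C
Reagents that add atoms: tert-butyldimethylsilyl chloride, CC(C)(C)[Si](C)(C)Cl
Why: Silylation of the secondary allylic alcohol gives a base-stable, non-chelating, non-migrating group at O9 for steps 8 to 15.

**Step 8**
Reactants: 10 silyl ether lactone
Product: 12 (3R,3aS,5S,7aR)-5-[(tert-butyldimethylsilyl)oxy]-3,6-dimethyl-3a,4,5,7a-tetrahydro-1-benzofuran-2(3H)-one, via lithium enolate 11 (not isolated)
Conditions: LiN(iPr)2, THF, −78 °C; then 2,6-di-tert-butyl-4-methylphenol, −78 °C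
Reagents that add atoms: lithium diisopropylamide, CC(C)[N-]C(C)C.[Li+] (lithium in 11 only)
Why: Kinetic C-protonation of the lactone enolate from the convex face of the cis-fused bicycle should put H11 exo and the methyl endo (cis to C8), converging both epimers on 11R.

**Step 9**
Reactants: 12 all-cis bicyclic lactone
Product: 14 (2R,3S,4R)-3-{(2S)-2-[(tert-butyldimethylsilyl)oxy]-3-oxobutyl}-4-methyl-5-oxooxolane-2-carbaldehyde, via secondary ozonide 13 (not isolated)
Conditions: O3, CH2Cl2, −78 °C; then PPh3, −78 → 23 °C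
Reagents that add atoms: ozone, [O-][O+]=O
Why: Ozonolysis with reductive work-up cleaves the only C=C bond and gives the C5 aldehyde and the C10 methyl ketone without touching C6, C7, C9 or C11.

**Step 10**
Reactants: 14 keto aldehyde; 15 ethyltriphenylphosphonium iodide
Product: 16 (3R,4S,5R)-4-{(2S)-2-[(tert-butyldimethylsilyl)oxy]-3-oxobutyl}-5-[(1Z)-2-iodoprop-1-en-1-yl]-3-methyloxolan-2-one
Conditions: 15, n-BuLi, THF, 23 °C; I2, −78 °C; NaN(SiMe3)2, −20 °C; then 14, −78 → −20 °C
Reagents that add atoms: iodine, II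
Why: Wittig olefination with the α-iodoethylidene ylide (Stork–Zhao type) should react at the aldehyde only and give the (Z)-2-iodoalkene, iodine cis to C6, as is usual for this non-stabilised ylide at low temperature.

**Step 11**
Reactants: 16 (Z)-vinyl iodide; 17 3-[(tert-butyldimethylsilyl)oxy]propanal
Product: 18 (3R,4S,5R)-4-{(2S)-2-[(tert-butyldimethylsilyl)oxy]-3-oxobutyl}-5-{(1Z,3R)-5-[(tert-butyldimethylsilyl)oxy]-3-hydroxy-2-methylpent-1-en-1-yl}-3-methyloxolan-2-one
Conditions: CrCl2 (4 equiv), (S)-N-[2-(4-isopropyl-4,5-dihydro-1,3-oxazol-2-yl)-6-methylphenyl]methanesulfonamide (4.4 equiv; enantiomer selected for Si-face addition), Et3N, THF, 23 °C; then NiCl2 (10 mol %), 16, 17 (2 equiv), 23 °C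
Reagents that add atoms: none
Why: In this Nozaki–Hiyama–Kishi coupling the alkenylchromium keeps the olefin geometry and adds to the aldehyde rather than the ketone or lactone; the chiral sulfonamide–oxazoline ligand on chromium is to direct addition to the Si face of 17, setting 3R.

**Step 12**
Reactants: 18 allylic alcohol
Product: 19 (3R,4S,5R)-4-{(2S)-2-[(tert-butyldimethylsilyl)oxy]-3-oxobutyl}-5-{(1Z,3R)-3,5-bis[(tert-butyldimethylsilyl)oxy]-2-methylpent-1-en-1-yl}-3-methyloxolan-2-one
Conditions: TBSCl, imidazole, DMF, 23 °C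
Reagents that add atoms: tert-butyldimethylsilyl chloride, CC(C)(C)[Si](C)(C)Cl
Why: Silylation protects O3 with a group that cannot be displaced or attacked by the C1 ylide, unlike an allylic acetate.

**Step 13**
Reactants: 19 tris-silyl ether
Product: 20 (3R,4S,5R)-4-{(2S)-2-[(tert-butyldimethylsilyl)oxy]-3-oxobutyl}-5-{(1Z,3R)-3-[(tert-butyldimethylsilyl)oxy]-5-hydroxy-2-methylpent-1-en-1-yl}-3-methyloxolan-2-one
Conditions: HF·pyridine, pyridine, THF, 0 °C
Reagents that add atoms: none
Why: Buffered HF·pyridine should cleave the primary silyl ether much faster than the two hindered secondary ones (steric rate difference in desilylation).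

**Step 14**
Reactants: 20 primary alcohol
Product: 22 diphenyl{(3R,4Z)-3-[(tert-butyldimethylsilyl)oxy]-4-methyl-5-[(2R,3S,4R)-4-methyl-5-oxo-3-{(2S)-2-[(tert-butyldimethylsilyl)oxy]-3-oxobutyl}oxolan-2-yl]pent-4-en-1-yl}sulfonium trifluoromethanesulfonate, via primary triflate 21 (not isolated)
Conditions: Tf2O, 2,6-di-tert-butylpyridine, CH2Cl2, −78 °C; then Ph2S (5 equiv), −78 → 23 °C
Reagents that add atoms: trifluoromethanesulfonic anhydride, O=S(=O)(OS(=O)(=O)C(F)(F)F)C(F)(F)F; diphenyl sulfide, c1ccc(cc1)Sc1ccccc1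
Why: O-Triflation of the primary alcohol followed by SN2 S-alkylation of diphenyl sulfide gives the alkyldiphenylsulfonium salt; the hindered pyridine cannot be alkylated.

**Step 15**
Reactants: 22 seco sulfonium triflate
Product: 25 (1R,3R,4Z,6R,7S,9S,10R,11R)-3,9-bis[(tert-butyldimethylsilyl)oxy]-1,10-epoxygermacr-4-en-12,6-olide, via sulfonium ylide 23 (not isolated), via alkoxide betaine 24 (not isolated)
Conditions: KN(SiMe3)2 (1.05 equiv, added over 3 h), THF (1 mM), −78 °C; then → −30 °C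
Reagents that add atoms: none
Why: Proposed new method: KN(SiMe3)2 removes a C1 proton, the only C–H α to sulfur and several pKa units more acidic than the ketone or lactone α-hydrogens, and the non-stabilised diphenylsulfonium ylide 23 adds irreversibly to the C10 methyl ketone to give betaine 24, whose alkoxide displaces diphenyl sulfide from C1 with inversion, so that the C1–C10 bond, the ten-membered carbocycle and the oxirane are made in one operation. The closest known reaction type is the Corey–Chaykovsky epoxidation of ketones with alkyldiphenylsulfonium ylides, which has intramolecular precedent only for common ring sizes and has not been used to close a ten-membered carbocycle. The carbocycle closes by 10-exo-trig addition of C1 to the C10 carbonyl and the oxirane by 3-exo-tet substitution at C1. C10 is controlled by C9: polar Felkin–Anh attack anti to the C9–OTBS bond gives the anti relation of O9 and O10 found in the target; C1 is controlled by the ring, because the betaine rotamer with S+ anti to O− and C2 gauche to C9 is the one expected to be accommodated by the tether containing the 4Z olefin and the cis-fused lactone, and it collapses to the cis-oxirane (C2 and C9 cis). The step needs ylide formation in preference to enolisation or elimination of Ph2S (pKa gap, low temperature), ketone in preference to lactone addition (carbonyl electrophilicity) and cyclisation in preference to oligomerisation (1 mM, slow addition of base).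

**Step 16**
Reactants: 25 bis-silyl epoxy lactone
Product: 26 (1R,3R,4Z,6R,7S,9S,10S,11R)-3,9-dihydroxy-1,10-epoxygermacr-4-en-12,6-olide (same geometry as 25; the C10 descriptor changes by priority only)
Conditions: Bu4NF, AcOH (1:1), THF, 0 → 23 °C
Reagents that add atoms: none
Why: Fluoride-mediated desilylation; the acetic acid buffer should keep the C9 alkoxide from opening the adjacent oxirane (Payne-type migration).

**Step 17**
Reactants: 26 epoxy diol
Product: 27 (1R,3R,4Z,6R,7S,9S,10R,11R)-3,9-diacetoxy-1,10-epoxygermacr-4-en-12,6-olide (CNP0250285.2)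
Conditions: Ac2O, pyridine, DMAP (cat.), CH2Cl2, 0 → 23 °C
Reagents that add atoms: acetic anhydride, CC(=O)OC(C)=O
Why: DMAP-catalysed acylation of both secondary alcohols; no stereocentre is affected.

**Compound list**

1 | (R)-(−)-carvone, (5R)-2-methyl-5-(prop-1-en-2-yl)cyclohex-2-en-1-one | CC1=CC[C@H](CC1=O)C(C)=C | starting material
2 | lithium (3R)-6-methyl-3-(prop-1-en-2-yl)cyclohexa-1,5-dien-1-olate | CC1=CC[C@H](C=C1[O-])C(C)=C.[Li+] | intermediate
3 | (3R)-6-methyl-3-(prop-1-en-2-yl)cyclohexa-1,5-dien-1-yl trifluoromethanesulfonate | CC1=CC[C@H](C=C1OS(=O)(=O)C(F)(F)F)C(C)=C | intermediate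
4 | (5R)-2-methyl-5-(prop-1-en-2-yl)cyclohexa-1,3-diene | CC1=CC[C@H](C=C1)C(C)=C | intermediate
5 | 9-{2-[(1S)-4-methylcyclohexa-2,4-dien-1-yl]propyl}-9-borabicyclo[3.3.1]nonane | CC1=CC[C@H](C=C1)C(C)CB1C2CCCC1CCC2 | intermediate
6 | 2-[(1R)-4-methylcyclohexa-2,4-dien-1-yl]propan-1-ol (both C2 epimers) | CC1=CC[C@H](C=C1)C(C)CO | intermediate
7 | 2-[(1R)-4-methylcyclohexa-2,4-dien-1-yl]propanoic acid (both C2 epimers) | CC1=CC[C@H](C=C1)C(C)C(=O)O | intermediate
8 | (3aS,5S,7aR)-3,6-dimethyl-2-oxo-2,3,3a,4,5,7a-hexahydro-1-benzofuran-5-yl acetate (both C3 epimers) | CC(=O)O[C@H]1C[C@@H]2[C@H](C=C1C)OC(=O)C2C | intermediate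
9 | (3aS,5S,7aR)-5-hydroxy-3,6-dimethyl-3a,4,5,7a-tetrahydro-1-benzofuran-2(3H)-one (both C3 epimers) | O[C@H]1C[C@@H]2[C@H](C=C1C)OC(=O)C2C | intermediate
10 | (3aS,5S,7aR)-5-[(tert-butyldimethylsilyl)oxy]-3,6-dimethyl-3a,4,5,7a-tetrahydro-1-benzofuran-2(3H)-one (both C3 epimers) | CC(C)(C)[Si](C)(C)O[C@H]1C[C@@H]2[C@H](C=C1C)OC(=O)C2C | intermediate
11 | lithium enolate of 10 (lactone C2 olate, C2=C3) | CC(C)(C)[Si](C)(C)O[C@H]1C[C@@H]2[C@H](C=C1C)OC([O-])=C2C.[Li+] | intermediate
12 | (3R,3aS,5S,7aR)-5-[(tert-butyldimethylsilyl)oxy]-3,6-dimethyl-3a,4,5,7a-tetrahydro-1-benzofuran-2(3H)-one | CC(C)(C)[Si](C)(C)O[C@H]1C[C@@H]2[C@H](C=C1C)OC(=O)[C@@H]2C | intermediate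
13 | secondary ozonide of 12 (1,2,4-trioxolane bridging the former alkene carbons C5 and C10) | CC(C)(C)[Si](C)(C)O[C@H]1C[C@@H]2[C@H](C3OOC1(C)O3)OC(=O)[C@@H]2C | intermediate
14 | (2R,3S,4R)-3-{(2S)-2-[(tert-butyldimethylsilyl)oxy]-3-oxobutyl}-4-methyl-5-oxooxolane-2-carbaldehyde | CC(C)(C)[Si](C)(C)O[C@H](C(C)=O)C[C@@H]1[C@H](C=O)OC(=O)[C@@H]1C | intermediate
15 | ethyltriphenylphosphonium iodide | CC[P+](c1ccccc1)(c1ccccc1)c1ccccc1.[I-] | starting material
16 | (3R,4S,5R)-4-{(2S)-2-[(tert-butyldimethylsilyl)oxy]-3-oxobutyl}-5-[(1Z)-2-iodoprop-1-en-1-yl]-3-methyloxolan-2-one | CC(C)(C)[Si](C)(C)O[C@H](C(C)=O)C[C@@H]1[C@H](/C=C(/C)I)OC(=O)[C@@H]1C | intermediate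
17 | 3-[(tert-butyldimethylsilyl)oxy]propanal | CC(C)(C)[Si](C)(C)OCCC=O | starting material
18 | (3R,4S,5R)-4-{(2S)-2-[(tert-butyldimethylsilyl)oxy]-3-oxobutyl}-5-{(1Z,3R)-5-[(tert-butyldimethylsilyl)oxy]-3-hydroxy-2-methylpent-1-en-1-yl}-3-methyloxolan-2-one | CC(C)(C)[Si](C)(C)O[C@H](C(C)=O)C[C@@H]1[C@H](/C=C(/C)[C@H](O)CCO[Si](C)(C)C(C)(C)C)OC(=O)[C@@H]1C | intermediate
19 | (3R,4S,5R)-4-{(2S)-2-[(tert-butyldimethylsilyl)oxy]-3-oxobutyl}-5-{(1Z,3R)-3,5-bis[(tert-butyldimethylsilyl)oxy]-2-methylpent-1-en-1-yl}-3-methyloxolan-2-one | CC(C)(C)[Si](C)(C)O[C@H](C(C)=O)C[C@@H]1[C@H](/C=C(/C)[C@H](O[Si](C)(C)C(C)(C)C)CCO[Si](C)(C)C(C)(C)C)OC(=O)[C@@H]1C | intermediate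
20 | (3R,4S,5R)-4-{(2S)-2-[(tert-butyldimethylsilyl)oxy]-3-oxobutyl}-5-{(1Z,3R)-3-[(tert-butyldimethylsilyl)oxy]-5-hydroxy-2-methylpent-1-en-1-yl}-3-methyloxolan-2-one | CC(C)(C)[Si](C)(C)O[C@H](C(C)=O)C[C@@H]1[C@H](/C=C(/C)[C@H](O[Si](C)(C)C(C)(C)C)CCO)OC(=O)[C@@H]1C | intermediate
21 | primary triflate of 20 (C1–OSO2CF3) | CC(C)(C)[Si](C)(C)O[C@H](C(C)=O)C[C@@H]1[C@H](/C=C(/C)[C@H](O[Si](C)(C)C(C)(C)C)CCOS(=O)(=O)C(F)(F)F)OC(=O)[C@@H]1C | intermediate
22 | diphenyl{(3R,4Z)-3-[(tert-butyldimethylsilyl)oxy]-4-methyl-5-[(2R,3S,4R)-4-methyl-5-oxo-3-{(2S)-2-[(tert-butyldimethylsilyl)oxy]-3-oxobutyl}oxolan-2-yl]pent-4-en-1-yl}sulfonium trifluoromethanesulfonate | CC(C)(C)[Si](C)(C)O[C@H](C(C)=O)C[C@@H]1[C@H](/C=C(/C)[C@H](O[Si](C)(C)C(C)(C)C)CC[S+](c2ccccc2)c2ccccc2)OC(=O)[C@@H]1C.[O-]S(=O)(=O)C(F)(F)F | intermediate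
23 | sulfonium ylide of 22 (carbanion at C1) | CC(C)(C)[Si](C)(C)O[C@H](C(C)=O)C[C@@H]1[C@H](/C=C(/C)[C@H](O[Si](C)(C)C(C)(C)C)C[CH-][S+](c2ccccc2)c2ccccc2)OC(=O)[C@@H]1C | intermediate
24 | ten-membered betaine (C1–S+Ph2, C10–O−) | CC(C)(C)[Si](C)(C)O[C@H]1C[C@@H]2[C@H](/C=C(/C)[C@H](O[Si](C)(C)C(C)(C)C)C[C@H]([S+](c3ccccc3)c3ccccc3)[C@@]1(C)[O-])OC(=O)[C@@H]2C | intermediate
25 | (1R,3R,4Z,6R,7S,9S,10R,11R)-3,9-bis[(tert-butyldimethylsilyl)oxy]-1,10-epoxygermacr-4-en-12,6-olide | CC(C)(C)[Si](C)(C)O[C@H]1C[C@@H]2[C@H](/C=C(/C)[C@H](O[Si](C)(C)C(C)(C)C)C[C@H]3O[C@@]13C)OC(=O)[C@@H]2C | intermediate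
26 | (1R,3R,4Z,6R,7S,9S,10S,11R)-3,9-dihydroxy-1,10-epoxygermacr-4-en-12,6-olide | O[C@H]1C[C@@H]2[C@H](/C=C(/C)[C@H](O)C[C@H]3O[C@@]13C)OC(=O)[C@@H]2C | intermediate
27 | (1R,3R,4Z,6R,7S,9S,10R,11R)-3,9-diacetoxy-1,10-epoxygermacr-4-en-12,6-olide (CNP0250285.2) | CC(=O)O[C@H]1C[C@@H]2[C@H](/C=C(/C)[C@H](OC(C)=O)C[C@H]3O[C@@]13C)OC(=O)[C@@H]2C | target

**Step count and risks**

Total step count: 17. Longest linear sequence: 17 steps, from (R)-carvone 1 to 27.

Steps most likely to fail:

1. Step 15 (proposed new method). What may go wrong: oligomerisation instead of ring closure, loss of Ph2S by elimination before the ylide adds, or closure through the betaine rotamer that leads to the trans-oxirane.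

2. Step 11. What may go wrong: poor facial selectivity at the aldehyde, because no resident stereocentre lies near C3 and the sense of induction of the ligand is not secured. The fallback sets out from 16 and 17. The coupling is run without the chiral ligand (CrCl2, NiCl2 cat., DMSO) and should give 18 together with its 3S epimer F1. After chromatographic separation, F1 is inverted by Mitsunobu esterification with chloroacetic acid (PPh3, DIAD) to the 3R chloroacetate F2, and thiourea with NaHCO3 in ethanol cleaves it to 18, where the route is rejoined.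

3. Step 10. What may go wrong: incomplete conversion, erosion of the Z/E ratio, and epimerisation of the α-oxygenated aldehyde at C6 by the basic ylide. The fallback sets out from 14. Base-free dibromo-olefination (CBr4, PPh3, Zn, CH2Cl2) gives the 1,1-dibromoalkene F3. Palladium-catalysed Negishi coupling with MeZnCl and PdCl2(DPEphos) should replace selectively the bromine trans to C6 and give the (Z)-bromoalkene F4. F4 takes the place of 16 in the Ni/Cr coupling of step 11 and rejoins the route at 18.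

**Further compounds**

F1 | step 11 | 3S epimer of 18, (3R,4S,5R)-4-{(2S)-2-[(tert-butyldimethylsilyl)oxy]-3-oxobutyl}-5-{(1Z,3S)-5-[(tert-butyldimethylsilyl)oxy]-3-hydroxy-2-methylpent-1-en-1-yl}-3-methyloxolan-2-one | CC(C)(C)[Si](C)(C)O[C@H](C(C)=O)C[C@@H]1[C@H](/C=C(/C)[C@@H](O)CCO[Si](C)(C)C(C)(C)C)OC(=O)[C@@H]1C
F2 | step 11 | 3R chloroacetate of 18 | CC(C)(C)[Si](C)(C)O[C@H](C(C)=O)C[C@@H]1[C@H](/C=C(/C)[C@H](OC(=O)CCl)CCO[Si](C)(C)C(C)(C)C)OC(=O)[C@@H]1C
F3 | step 10 | (3R,4S,5R)-4-{(2S)-2-[(tert-butyldimethylsilyl)oxy]-3-oxobutyl}-5-(2,2-dibromoethenyl)-3-methyloxolan-2-one | CC(C)(C)[Si](C)(C)O[C@H](C(C)=O)C[C@@H]1[C@H](C=C(Br)Br)OC(=O)[C@@H]1C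
F4 | step 10 | (3R,4S,5R)-4-{(2S)-2-[(tert-butyldimethylsilyl)oxy]-3-oxobutyl}-5-[(1Z)-2-bromoprop-1-en-1-yl]-3-methyloxolan-2-one | CC(C)(C)[Si](C)(C)O[C@H](C(C)=O)C[C@@H]1[C@H](/C=C(/C)Br)OC(=O)[C@@H]1C
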